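## Analysis of the target

The target is an open-chain 1,5-bis(3,4-dimethoxyphenyl)pent-4-ene; its only rings are the two veratryl rings. C1 is a benzylic secondary carbinol, C2 carries the CH2O carbon C2', C3 is an allylic methylene and C4=C5 is an E styrene. The C2' oxygen is acylated by (Z)-2-(hydroxymethyl)but-2-enoic acid, a trisubstituted enoate with a free allylic hydroxyl and the methyl group cis to the carboxyl. C1 is S and C2 is R; with aryl–C1–C2–C2' drawn as a zigzag, the C1 hydroxyl and the C3 branch on C2 lie on the same side, so the core is a syn 2-substituted 1-aryl-propane-1,3-diol acylated on its primary oxygen. Sensitive points are the electron-rich benzylic carbinol (ionises under acid), the Z enoate (isomerises to E when the acid is turned into an acylating agent), the 1,3-diol monoester (acyl migration under base) and two alkenes that rule out hydrogenolytic or oxidative deprotection. The difficulty is to set C2 absolutely and C1 relative to it in a chain with no ring to relay information, while securing E geometry at C4=C5, Z geometry in the ester and acylation of the primary hydroxyl only. The strategy rests on the C2–C3 bond lying allylic to the E C4=C5 alkene: with C1 at the acid level, C1(=O)–C2–C3–C4=C5 is a γ,δ-unsaturated acid, so the C2–C3 bond, the C2 configuration and the alkene geometry can all be derived from one C5–O stereocentre of an allylic ester by a [3,3] shift.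

## Retrosynthetic reasoning

**Ester C2'–O bond and the side-chain silyl ether.** Target 25 is traced to its silyl ether 24, and 24 to diol 17 and the Z acid 23. The ester is the most labile bond and is cut last, which makes the route convergent. The forward step must acylate only the primary hydroxyl and must not isomerise the Z alkene. A Mitsunobu esterification meets both needs, because it activates the alcohol and never turns 23 into an acylating agent. Silyl protection is used because benzyl-type ethers could not be removed beside two alkenes and two electron-rich arenes.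

**C1–H bond.** Diol 17 comes from hydroxy ketone 16, which comes from silyl ether 15. Cutting here lets C2, once set, control C1: the free C2' hydroxyl and the ketone oxygen bind one metal, and a chelating hydride donor attacks anti to the C3 branch. This gives the syn relationship of the target.

**C1–aryl bond.** Ketone 15 is cut between C1 and its aryl ring into Weinreb amide 11 and aryl Grignard reagent 13, which is made from bromide 12. Amide 11 comes from acid 10. This makes one veratryl ring a simple nucleophile and exposes the γ,δ-unsaturated acid that the key step needs.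

**C2–C3 bond (key disconnection).** Acid 10 is traced through silyl ester 9 and ketene acetal 8 to allylic ester 7. The cut is made here, and not at C1–C2 or C3–C4, because it is the only one that creates the C2 stereocentre, the C2–C3 bond and the E alkene in one stereospecific event. The forward reaction must enolise 7 with one geometry, trap the enolate before the β-silyloxy group is lost, and rearrange through a single chair.

**Ester C–O bond of 7 and the carbinol.** Ester 7 is cut into the S alcohol 3 and acid 6. Alcohol 3 comes from racemate 2 by enzymatic resolution, and 2 from aldehyde 1 by addition of a vinylmetal. Acid 6 comes from ester 5 and hydroxy ester 4. This part is kept short and conventional, so that the risk of the route sits in the rearrangement.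

**Side-chain C–CO2H bond.** Acid 23 is traced through alkenyllithium 22 to iodide 21, then to iodo alcohol 20, stannane 19 and alkyne 18. The Z geometry requires anti addition of hydrogen and a metal across the alkyne, with the metal on the carbon next to the CH2OH group. A hydroxyl-directed trans-hydrostannation provides this, whereas the classical hydroalumination of propargylic alcohols would place the metal on the other carbon.

## Alternatives that were turned down

**Alternative 1:** The C1–O bond would be made by oxidising a benzylic methylene. The precursor is (R)-3-[(tert-butyldiphenylsilyloxy)methyl]-4-(3,4-dimethoxyphenyl)butanoic acid A2, which already contains C2. DDQ would take hydride from C1 and the carboxyl group would capture the cation, giving (4R,5S)-4-[(tert-butyldiphenylsilyloxy)methyl]-5-(3,4-dimethoxyphenyl)dihydrofuran-2(3H)-one A1, the trans lactone. Half-reduction of the lactone carbonyl, a benzylidene olefination at that carbon (C4) and desilylation would then lead to diol 17.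
- For: the 3,4-dimethoxybenzyl position is well suited to hydride abstraction, the C1–O bond is formed directly, and neither an aryl nucleophile nor a ketone reduction is needed. On that point it is stronger than the chosen route. The benzylic lactone can also re-ionise, so the trans isomer could be reached under equilibrating conditions.
- Against: the key step sets only C1 relative to C2, so A2 must first be made as a single enantiomer by separate chemistry. The trans preference for closing a five-membered ring onto a planar cation beside one CH2OSi group is modest. The styrene cannot be present during the oxidation and would have to come later from a semi-stabilised ylide, which usually gives E/Z mixtures.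
- Comparison: the step count is no shorter. The chosen strategy offers in its place the C2 configuration and the E alkene from one stereospecific pericyclic step.

**Alternative 2:** C2 would be set from C1 through a silicon tether. The precursor is {[(S,E)-1,5-bis(3,4-dimethoxyphenyl)-2-methylidenepent-4-en-1-yl]oxy}dimethylsilane A4. Under Pt2[(CH2=CHSiMe2)2O]3 (zerovalent platinum) its Si–H would add across the C2=C2' methylidene in a 5-endo sense, giving (4S,5S)-5-(3,4-dimethoxyphenyl)-4-[(E)-3-(3,4-dimethoxyphenyl)prop-2-en-1-yl]-2,2-dimethyl-1-oxa-2-silacyclopentane A3, the cis ring. Oxidative cleavage of the C–Si bond would give diol 17 directly.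
- For: intramolecular hydrosilylation of 2-substituted allylic silyl ethers is a known route to syn 1,3-diols, which is the relationship needed. The sequence to 17 would be shorter than the chosen one, so it is stronger on step economy.
- Against: A4 contains a skipped diene. The platinum hydride can isomerise it into conjugation or add to the styrene. The parent carbinol, an aryl dienyl carbinol, must be obtained enantiopure from a 2-metallated 1,4-diene that is not easy to make. The level of 1,2-induction with a bulky cinnamyl group on the alkene is uncertain.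
- Comparison: the chosen strategy is longer, but its key step has no competing alkene and takes its absolute configuration from a cheap resolved carbinol.

**Alternative 3:** Both stereocentres would be set by a reduction with dynamic kinetic resolution. The precursor is racemic ethyl (E)-2-(3,4-dimethoxybenzoyl)-5-(3,4-dimethoxyphenyl)pent-4-enoate A6, available by cinnamylation of a β-keto ester. Transfer hydrogenation with RuCl(p-cymene)[(S,S)-TsDPEN] (divalent ruthenium) and HCO2H/NEt3 would form the C1–H bond while C2 epimerises, giving ethyl (2S,E)-2-[(S)-(3,4-dimethoxyphenyl)(hydroxy)methyl]-5-(3,4-dimethoxyphenyl)pent-4-enoate A5, the syn hydroxy ester. Hydride reduction of the ester would give diol 17.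
- For: it is by far the shortest access to 17, is catalytic in the chiral element, and takes the E alkene from a cinnamyl building block. On step economy it is clearly stronger than the chosen route.
- Against: the catalyst should control the face of the aryl ketone well, but the syn/anti outcome for an acyclic α-alkyl β-aryl β-keto ester without a directing α-heteroatom is not dependable. A pair of diastereomers, each enantioenriched, is a realistic result. The doubly methoxylated aryl ketone is also a slow hydride acceptor.
- Comparison: the chosen strategy gives up brevity for two stereochemical events that can each be predicted from a defined transition state, a chair [3,3] shift and a zinc chelate.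

Key step: step 6

## Route

Remark on the chemistry: the chain is numbered C1 (benzylic carbinol) to C5 (styrene terminus), and C2' is the CH2O carbon on C2. It is assumed that in the lipase acylation the R alcohol is the fast enantiomer, as the empirical rule for secondary carbinols with aryl as the large group predicts, so that the S alcohol is recovered.

Step 1
Reactants: 1 veratraldehyde (3,4-dimethoxybenzaldehyde)
Product: 2 rac-1-(3,4-dimethoxyphenyl)prop-2-en-1-ol
Conditions: CH2=CHMgBr, THF, 0 °C; aq. NH4Cl
Reagents that add atoms: vinylmagnesium bromide, C=C[Mg]Br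
Why: Grignard 1,2-addition to a non-enolisable aromatic aldehyde; the carbinol centre forms as a racemate, and a neutral work-up spares the acid-labile electron-rich allylic alcohol.

Step 2
Reactants: 2 rac-1-(3,4-dimethoxyphenyl)prop-2-en-1-ol
Product: 3 (S)-1-(3,4-dimethoxyphenyl)prop-2-en-1-ol
Conditions: Novozym 435 (immobilised Candida antarctica lipase B), vinyl acetate, MTBE, 30 °C, stopped slightly past half conversion; chromatography on Et3N-deactivated SiO2
Reagents that add atoms: none
Why: Lipase-catalysed kinetic resolution by irreversible transesterification; with aryl as the large and vinyl as the medium group the R alcohol should be acetylated, so that 3 is recovered as the unreacted S enantiomer in high enantiomeric purity under neutral conditions.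

Step 3
Reactants: 4 methyl 3-hydroxypropanoate
Product: 5 methyl 3-(tert-butyldimethylsilyloxy)propanoate
Conditions: TBSCl, imidazole, DMF, 0 °C → rt
Reagents that add atoms: tert-butyldimethylsilyl chloride, CC(C)(C)[Si](C)(C)Cl
Why: Standard silylation of a primary alcohol; the bulky, non-chelating silyl ether is chosen because it should not redirect the lithium during the enolisation of step 6.

Step 4
Reactants: 5 methyl 3-(tert-butyldimethylsilyloxy)propanoate
Product: 6 3-(tert-butyldimethylsilyloxy)propanoic acid
Conditions: LiOH·H2O, THF/H2O, 0 °C → rt; cold 1 M HCl to pH 4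
Reagents that add atoms: lithium hydroxide, [Li+].[OH-]
Why: Saponification of a methyl ester; hydroxide attacks the acyl carbon faster than it removes the α proton, so loss of silanolate by elimination should stay minor, and mild acidification keeps the silyl ether.

Step 5
Reactants: 3 (S)-1-(3,4-dimethoxyphenyl)prop-2-en-1-ol; 6 3-(tert-butyldimethylsilyloxy)propanoic acid
Product: 7 (S)-1-(3,4-dimethoxyphenyl)allyl 3-(tert-butyldimethylsilyloxy)propanoate
Conditions: DCC, DMAP (cat.), CH2Cl2, 0 °C; chromatography on Et3N-deactivated SiO2
Reagents that add atoms: none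
Why: Steglich esterification under neutral, cold conditions; the C–O bond at the stereocentre is not touched, so the S configuration is kept, and acid-promoted ionisation of the electron-rich allylic ester to its cinnamyl isomer is avoided.

Step 6
Reactants: 7 (S)-1-(3,4-dimethoxyphenyl)allyl 3-(tert-butyldimethylsilyloxy)propanoate
Product: 10 (R,E)-2-[(tert-butyldimethylsilyloxy)methyl]-5-(3,4-dimethoxyphenyl)pent-4-enoic acid, via trimethylsilyl ketene acetal 8 (not isolated), via trimethylsilyl ester 9 (not isolated)
Conditions: LiN(iPr)2, Me3SiCl (present from the start), THF, −78 °C → rt; aq. citric acid work-up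
Reagents that add atoms: none
Why: LiN(iPr)2 removes an α proton of 7 through the cyclic transition state that prevails in THF without polar additives, and the Me3SiCl already present silylates the enolate on oxygen at −78 °C, so that ketene acetal 8, with the CH2OSi carbon cis to the allyloxy oxygen, should form before silanolate can be expelled from the β position. On warming, 8 undergoes a concerted suprafacial [3,3]-sigmatropic shift, the Ireland–Claisen rearrangement in its known form with 1,3-chirality transfer from a secondary 1-arylallyl ester: C2–C3 forms as C5–O breaks, and silyl ester 9 is hydrolysed to 10 on work-up. No ring is closed; the only cyclic array is the six-membered chair transition state. The new stereocentre C2 is controlled by the S carbinol carbon C5 of 7: the aryl group takes the equatorial position of the chair, away from the OSiMe3 group, which fixes the face of the allyl unit that bonds to C2 and at the same time gives the E C4=C5 alkene. With the CH2OSi substituent pseudo-axial on the ketene acetal terminus, this chair leads to the R configuration at C2. The step needs a single ketene acetal geometry and a chair in preference to a boat; the first rests on kinetic enolisation of an ester whose silyl ether does not chelate lithium, the second on the unconstrained acyclic substrate. The basic, cold medium also protects the benzylic C5–O bond from ionisation, which would transpose the ester to the achiral cinnamyl isomer.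

Step 7
Reactants: 10 (R,E)-2-[(tert-butyldimethylsilyloxy)methyl]-5-(3,4-dimethoxyphenyl)pent-4-enoic acid
Product: 11 (R,E)-2-[(tert-butyldimethylsilyloxy)methyl]-5-(3,4-dimethoxyphenyl)-N-methoxy-N-methylpent-4-enamide
Conditions: MeNHOMe·HCl, EDC·HCl, HOBt, N-methylmorpholine, CH2Cl2, 0 °C → rt
Reagents that add atoms: N,O-dimethylhydroxylamine hydrochloride, CNOC.Cl
Why: Carbodiimide/HOBt amide coupling to the Weinreb amide; the α proton of the activated ester is only weakly acidic and the base is a tertiary amine, so C2 should keep its configuration.

Step 8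
Reactants: 12 4-bromo-1,2-dimethoxybenzene
Product: 13 3,4-dimethoxyphenylmagnesium bromide (THF solution, titrated)
Conditions: Mg, I2 (cat.), THF, reflux
Reagents that add atoms: magnesium, [Mg]
Why: Grignard formation by insertion of magnesium into the aryl C–Br bond; the solution is used directly in step 9.

Step 9
Reactants: 11 (R,E)-2-[(tert-butyldimethylsilyloxy)methyl]-5-(3,4-dimethoxyphenyl)-N-methoxy-N-methylpent-4-enamide; 13 3,4-dimethoxyphenylmagnesium bromide
Product: 15 (R,E)-2-[(tert-butyldimethylsilyloxy)methyl]-1,5-bis(3,4-dimethoxyphenyl)pent-4-en-1-one, via magnesium hemiaminal chelate 14 (not isolated)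
Conditions: THF, 0 °C → rt; cold aq. NH4Cl
Reagents that add atoms: none
Why: Aryl Grignard addition to a Weinreb amide; chelate 14 survives until the quench, which prevents over-addition and keeps the α stereocentre away from a free ketone under basic conditions, and the cold buffered quench limits enolisation of 15.

Step 10
Reactants: 15 (R,E)-2-[(tert-butyldimethylsilyloxy)methyl]-1,5-bis(3,4-dimethoxyphenyl)pent-4-en-1-one
Product: 16 (R,E)-1,5-bis(3,4-dimethoxyphenyl)-2-(hydroxymethyl)pent-4-en-1-one
Conditions: HF·pyridine, pyridine, THF, 0 °C → rt
Reagents that add atoms: none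
Why: Fluoride cleavage of a primary silyl ether under buffered, weakly acidic conditions; basic fluoride sources are avoided because the β-hydroxy ketone could epimerise at C2, dehydrate or undergo retro-aldol cleavage.

Step 11
Reactants: 16 (R,E)-1,5-bis(3,4-dimethoxyphenyl)-2-(hydroxymethyl)pent-4-en-1-one
Product: 17 (1S,2R,E)-1,5-bis(3,4-dimethoxyphenyl)-2-(hydroxymethyl)pent-4-en-1-ol
Conditions: Zn(BH4)2, Et2O, −30 → 0 °C; aq. NH4Cl
Reagents that add atoms: none
Why: Chelation-controlled borohydride reduction of a β-hydroxy ketone: zinc bridges the ketone oxygen and the C2' hydroxyl in a six-membered chelate, the C3 branch on C2 turns out of the aryl ketone plane to avoid the ortho hydrogens, and hydride attacks C1 from the opposite face. This sets C1 as S, syn to the C2 branch along aryl–C1–C2–C2'.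

Step 12
Reactants: 18 but-2-yn-1-ol
Product: 19 (Z)-2-(tributylstannyl)but-2-en-1-ol
Conditions: Bu3SnH, [Cp*RuCl]4 (cat.), CH2Cl2, rt
Reagents that add atoms: tributyltin hydride, CCCC[SnH](CCCC)CCCC
Why: Ruthenium-catalysed trans-hydrostannation of a propargylic alcohol; hydrogen bonding between the hydroxyl and the chloride ligand steers tin to the alkyne carbon next to the CH2OH group, and anti addition of H and Sn places the methyl group cis to tin, the geometry needed for the Z acid.

Step 13
Reactants: 19 (Z)-2-(tributylstannyl)but-2-en-1-ol
Product: 20 (Z)-2-iodobut-2-en-1-ol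
Conditions: I2, CH2Cl2, 0 °C
Reagents that add atoms: iodine, II
Why: Iododestannylation of an alkenylstannane is an ipso substitution that proceeds with retention of alkene geometry.

Step 14
Reactants: 20 (Z)-2-iodobut-2-en-1-ol
Product: 21 (Z)-tert-butyl[(2-iodobut-2-en-1-yl)oxy]dimethylsilane
Conditions: TBSCl, imidazole, CH2Cl2, 0 °C → rt
Reagents that add atoms: tert-butyldimethylsilyl chloride, CC(C)(C)[Si](C)(C)Cl
Why: Standard silylation of the primary allylic alcohol; the ether masks the side-chain hydroxyl during lithiation and esterification.

Step 15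
Reactants: 21 (Z)-tert-butyl[(2-iodobut-2-en-1-yl)oxy]dimethylsilane
Product: 23 (Z)-2-[(tert-butyldimethylsilyloxy)methyl]but-2-enoic acid, via alkenyllithium 22 (not isolated)
Conditions: t-BuLi (2.1 equiv), Et2O, −78 °C; CO2, −78 → 0 °C; cold 1 M HCl to pH 4
Reagents that add atoms: carbon dioxide, O=C=O
Why: Iodine–lithium exchange at −78 °C gives 22 with retention of geometry, and carboxylation gives the acid without any acyl activation that could isomerise the Z alkene; the low temperature suppresses silyl migration from oxygen to carbon and elimination to an allene.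

Step 16
Reactants: 17 (1S,2R,E)-1,5-bis(3,4-dimethoxyphenyl)-2-(hydroxymethyl)pent-4-en-1-ol; 23 (Z)-2-[(tert-butyldimethylsilyloxy)methyl]but-2-enoic acid
Product: 24 (2R,3S)-3-(3,4-dimethoxyphenyl)-2-[(E)-3-(3,4-dimethoxyphenyl)prop-2-en-1-yl]-3-hydroxypropyl (Z)-2-[(tert-butyldimethylsilyloxy)methyl]but-2-enoate
Conditions: PPh3, DIAD, THF, 0 °C (DIAD added last)
Reagents that add atoms: none
Why: Mitsunobu esterification: the less hindered primary hydroxyl of 17 is activated and displaced at C2' by the carboxylate of 23. Because the acid is never made into an acylating agent, the Z enoate cannot isomerise by conjugate addition–elimination, and the more hindered benzylic hydroxyl should stay free; C2' is not stereogenic, so no configuration is at stake.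

Step 17
Reactants: 24 (2R,3S)-3-(3,4-dimethoxyphenyl)-2-[(E)-3-(3,4-dimethoxyphenyl)prop-2-en-1-yl]-3-hydroxypropyl (Z)-2-[(tert-butyldimethylsilyloxy)methyl]but-2-enoate
Product: 25 (2R,3S)-3-(3,4-dimethoxyphenyl)-2-[(E)-3-(3,4-dimethoxyphenyl)prop-2-en-1-yl]-3-hydroxypropyl (Z)-2-(hydroxymethyl)but-2-enoate (CNP0417076.1)
Conditions: HF·pyridine, pyridine, THF, 0 °C
Reagents that add atoms: none
Why: Buffered fluoride desilylation of the primary allylic silyl ether; the medium is not basic enough for acyl migration to the C1 hydroxyl and not acidic enough to ionise the benzylic carbinol.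

## Compound list

1 | veratraldehyde (3,4-dimethoxybenzaldehyde) | COc1ccc(C=O)cc1OC | starting material
2 | rac-1-(3,4-dimethoxyphenyl)prop-2-en-1-ol | OC(C=C)c1ccc(OC)c(OC)c1 | intermediate
3 | (S)-1-(3,4-dimethoxyphenyl)prop-2-en-1-ol | O[C@@H](C=C)c1ccc(OC)c(OC)c1 | intermediate
4 | methyl 3-hydroxypropanoate | COC(=O)CCO | starting material
5 | methyl 3-(tert-butyldimethylsilyloxy)propanoate | COC(=O)CCO[Si](C)(C)C(C)(C)C | intermediate
6 | 3-(tert-butyldimethylsilyloxy)propanoic acid | OC(=O)CCO[Si](C)(C)C(C)(C)C | intermediate
7 | (S)-1-(3,4-dimethoxyphenyl)allyl 3-(tert-butyldimethylsilyloxy)propanoate | CC(C)(C)[Si](C)(C)OCCC(=O)O[C@@H](C=C)c1ccc(OC)c(OC)c1 | intermediate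
8 | (E)-3-(tert-butyldimethylsilyloxy)-1-[(S)-1-(3,4-dimethoxyphenyl)allyloxy]-1-(trimethylsilyloxy)prop-1-ene (CH2OSi cis to the allyloxy oxygen) | CC(C)(C)[Si](C)(C)OC/C=C(/O[Si](C)(C)C)O[C@@H](C=C)c1ccc(OC)c(OC)c1 | intermediate (not isolated)
9 | trimethylsilyl (R,E)-2-[(tert-butyldimethylsilyloxy)methyl]-5-(3,4-dimethoxyphenyl)pent-4-enoate | CC(C)(C)[Si](C)(C)OC[C@@H](C/C=C/c1ccc(OC)c(OC)c1)C(=O)O[Si](C)(C)C | intermediate (not isolated)
10 | (R,E)-2-[(tert-butyldimethylsilyloxy)methyl]-5-(3,4-dimethoxyphenyl)pent-4-enoic acid | CC(C)(C)[Si](C)(C)OC[C@@H](C/C=C/c1ccc(OC)c(OC)c1)C(=O)O | intermediate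
11 | (R,E)-2-[(tert-butyldimethylsilyloxy)methyl]-5-(3,4-dimethoxyphenyl)-N-methoxy-N-methylpent-4-enamide | CC(C)(C)[Si](C)(C)OC[C@@H](C/C=C/c1ccc(OC)c(OC)c1)C(=O)N(C)OC | intermediate
12 | 4-bromo-1,2-dimethoxybenzene | COc1ccc(Br)cc1OC | starting material
13 | 3,4-dimethoxyphenylmagnesium bromide | COc1ccc([Mg]Br)cc1OC | intermediate
14 | bromomagnesium alkoxide of the tetrahedral adduct of 11 and 13 (N-methoxy-N-methyl hemiaminal, C2 as R, hemiaminal carbon undefined) | CC(C)(C)[Si](C)(C)OC[C@@H](C/C=C/c1ccc(OC)c(OC)c1)C(O[Mg]Br)(N(C)OC)c1ccc(OC)c(OC)c1 | intermediate (not isolated)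
15 | (R,E)-2-[(tert-butyldimethylsilyloxy)methyl]-1,5-bis(3,4-dimethoxyphenyl)pent-4-en-1-one | CC(C)(C)[Si](C)(C)OC[C@@H](C/C=C/c1ccc(OC)c(OC)c1)C(=O)c1ccc(OC)c(OC)c1 | intermediate
16 | (R,E)-1,5-bis(3,4-dimethoxyphenyl)-2-(hydroxymethyl)pent-4-en-1-one | OC[C@@H](C/C=C/c1ccc(OC)c(OC)c1)C(=O)c1ccc(OC)c(OC)c1 | intermediate
17 | (1S,2R,E)-1,5-bis(3,4-dimethoxyphenyl)-2-(hydroxymethyl)pent-4-en-1-ol | OC[C@@H](C/C=C/c1ccc(OC)c(OC)c1)[C@H](O)c1ccc(OC)c(OC)c1 | intermediate
18 | but-2-yn-1-ol | CC#CCO | starting material
19 | (Z)-2-(tributylstannyl)but-2-en-1-ol | C/C=C(/CO)[Sn](CCCC)(CCCC)CCCC | intermediate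
20 | (Z)-2-iodobut-2-en-1-ol | C/C=C(/CO)I | intermediate
21 | (Z)-tert-butyl[(2-iodobut-2-en-1-yl)oxy]dimethylsilane | C/C=C(/CO[Si](C)(C)C(C)(C)C)I | intermediate
22 | 2-lithio derivative of 21, {1-[(tert-butyldimethylsilyloxy)methyl]prop-1-en-1-yl}lithium (methyl cis to lithium) | C/C=C(/CO[Si](C)(C)C(C)(C)C)[Li] | intermediate (not isolated)
23 | (Z)-2-[(tert-butyldimethylsilyloxy)methyl]but-2-enoic acid | C/C=C(/CO[Si](C)(C)C(C)(C)C)C(=O)O | intermediate
24 | (2R,3S)-3-(3,4-dimethoxyphenyl)-2-[(E)-3-(3,4-dimethoxyphenyl)prop-2-en-1-yl]-3-hydroxypropyl (Z)-2-[(tert-butyldimethylsilyloxy)methyl]but-2-enoate | C/C=C(/CO[Si](C)(C)C(C)(C)C)C(=O)OC[C@@H](C/C=C/c1ccc(OC)c(OC)c1)[C@H](O)c1ccc(OC)c(OC)c1 | intermediate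
25 | (2R,3S)-3-(3,4-dimethoxyphenyl)-2-[(E)-3-(3,4-dimethoxyphenyl)prop-2-en-1-yl]-3-hydroxypropyl (Z)-2-(hydroxymethyl)but-2-enoate | C/C=C(/CO)C(=O)OC[C@@H](C/C=C/c1ccc(OC)c(OC)c1)[C@H](O)c1ccc(OC)c(OC)c1 | target

## Step count and least certain steps

Total: 17 steps. Longest linear sequence: 10 steps (steps 1, 2, 5, 6, 7, 9, 10, 11, 16, 17). Steps 3–4, step 8 and steps 12–15 are side branches.

**Step 6 (key step).** Three processes could spoil it:
- loss of silanolate from the enolate by β-elimination before silylation;
- enolisation with mixed geometry, which lowers the enantiomeric purity of 10 because the two ketene acetal geometries lead to opposite configurations at C2 through the same chair;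
- ionisation of 7 with transposition to the cinnamyl ester before enolisation.

A small loss of enantiomeric purity could be repaired by crystallising a salt of 10 with a chiral amine. The fallback sets C2 by an auxiliary instead of by chirality transfer. It sets out from 12 and returns at 16.
- Heck coupling of 12 with pent-4-enoic acid (Pd(OAc)2, P(o-tol)3, Et3N, MeCN, 80 °C) would give (E)-5-(3,4-dimethoxyphenyl)pent-4-enoic acid F1.
- Activation with pivaloyl chloride/Et3N and reaction with lithiated (S)-4-benzyloxazolidin-2-one would give (S)-4-benzyl-3-[(E)-5-(3,4-dimethoxyphenyl)pent-4-enoyl]oxazolidin-2-one F2.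
- Hydroxymethylation of its titanium enolate (TiCl4, iPr2NEt, 1,3,5-trioxane, CH2Cl2, 0 °C), with the electrophile entering anti to the benzyl group, would give (S)-4-benzyl-3-[(R,E)-5-(3,4-dimethoxyphenyl)-2-(hydroxymethyl)pent-4-enoyl]oxazolidin-2-one F3.
- Transamination (Me3Al, MeNHOMe·HCl) would give (R,E)-5-(3,4-dimethoxyphenyl)-2-(hydroxymethyl)-N-methoxy-N-methylpent-4-enamide F4.
- Excess 13 would convert F4 into 16.

**Step 11.** Facial selectivity may be poor if reduction through an open, non-chelated conformer competes, which would give the C1 epimer. The fallback moves control from the substrate to a catalyst. It sets out from 15 and returns at 17. Reduction of 15 with 2-methyl-CBS-oxazaborolidine and BH3·SMe2 (whichever catalyst enantiomer sets C1 as S) should give (1S,2R,E)-2-[(tert-butyldimethylsilyloxy)methyl]-1,5-bis(3,4-dimethoxyphenyl)pent-4-en-1-ol F5. HF·pyridine then gives 17.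

**Step 16.** Activation may not stay at the primary hydroxyl. Activation of the benzylic hydroxyl could lead to ionisation, substitution or elimination at C1, and ring closure to an oxetane is also conceivable. The fallback reverses the roles and activates the acid. It sets out from 23 (with 17) and returns at 24. Treatment of 23 with 2,4,6-trichlorobenzoyl chloride and Et3N gives (Z)-2-[(tert-butyldimethylsilyloxy)methyl]but-2-enoic 2,4,6-trichlorobenzoic anhydride F6. A limiting amount of F6 is added to 17 at −20 °C, with only a trace of DMAP or none, so that the primary hydroxyl is acylated and the Z geometry can be checked before desilylation.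

**Step 9.** The hindered α-branched amide may react slowly, and ketone 15 may epimerise at C2 or lose silanolate by β-elimination if it meets base during a warm quench. The fallback forms the ketone under non-basic conditions. It sets out from 11 and returns at 15.
- Reduction of 11 with iBu2AlH at −78 °C gives (R,E)-2-[(tert-butyldimethylsilyloxy)methyl]-5-(3,4-dimethoxyphenyl)pent-4-enal F7.
- Addition of 13 at −78 °C gives (2R,E)-2-[(tert-butyldimethylsilyloxy)methyl]-1,5-bis(3,4-dimethoxyphenyl)pent-4-en-1-ol as a C1 epimer mixture F8.
- Oxidation with Dess–Martin periodinane/NaHCO3 gives 15.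

**Step 15.** The alkenyllithium may be lost before carboxylation, by silyl migration from oxygen to carbon or by elimination of silanolate to an allene, if the temperature rises. The fallback replaces the organolithium by a palladium acyl intermediate. It sets out from 21 and returns at 23. Hydroxycarbonylation of 21 (Pd(OAc)2, PPh3, CO at 1 atm, H2O, K2CO3, DMF, 50 °C) gives 23 directly. This detour makes no new compound (F0).

## Further compounds

F1 | step 6 | (E)-5-(3,4-dimethoxyphenyl)pent-4-enoic acid | OC(=O)CC/C=C/c1ccc(OC)c(OC)c1
F2 | step 6 | (S)-4-benzyl-3-[(E)-5-(3,4-dimethoxyphenyl)pent-4-enoyl]oxazolidin-2-one | O=C1OC[C@H](Cc2ccccc2)N1C(=O)CC/C=C/c1ccc(OC)c(OC)c1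
F3 | step 6 | (S)-4-benzyl-3-[(R,E)-5-(3,4-dimethoxyphenyl)-2-(hydroxymethyl)pent-4-enoyl]oxazolidin-2-one | O=C1OC[C@H](Cc2ccccc2)N1C(=O)[C@@H](CO)C/C=C/c1ccc(OC)c(OC)c1
F4 | step 6 | (R,E)-5-(3,4-dimethoxyphenyl)-2-(hydroxymethyl)-N-methoxy-N-methylpent-4-enamide | OC[C@@H](C/C=C/c1ccc(OC)c(OC)c1)C(=O)N(C)OC
F5 | step 11 | (1S,2R,E)-2-[(tert-butyldimethylsilyloxy)methyl]-1,5-bis(3,4-dimethoxyphenyl)pent-4-en-1-ol | CC(C)(C)[Si](C)(C)OC[C@@H](C/C=C/c1ccc(OC)c(OC)c1)[C@H](O)c1ccc(OC)c(OC)c1
F6 | step 16 | (Z)-2-[(tert-butyldimethylsilyloxy)methyl]but-2-enoic 2,4,6-trichlorobenzoic anhydride | C/C=C(/CO[Si](C)(C)C(C)(C)C)C(=O)OC(=O)c1c(Cl)cc(Cl)cc1Cl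
F7 | step 9 | (R,E)-2-[(tert-butyldimethylsilyloxy)methyl]-5-(3,4-dimethoxyphenyl)pent-4-enal | CC(C)(C)[Si](C)(C)OC[C@@H](C/C=C/c1ccc(OC)c(OC)c1)C=O
F8 | step 9 | (2R,E)-2-[(tert-butyldimethylsilyloxy)methyl]-1,5-bis(3,4-dimethoxyphenyl)pent-4-en-1-ol, C1 epimer mixture | CC(C)(C)[Si](C)(C)OC[C@@H](C/C=C/c1ccc(OC)c(OC)c1)C(O)c1ccc(OC)c(OC)c1
F0 | step 15 | none | none
A1 | alternative 1 | (4R,5S)-4-[(tert-butyldiphenylsilyloxy)methyl]-5-(3,4-dimethoxyphenyl)dihydrofuran-2(3H)-one (trans) | CC(C)(C)[Si](c1ccccc1)(c1ccccc1)OC[C@H]2CC(=O)O[C@@H]2c3ccc(OC)c(OC)c3
A2 | alternative 1 | (R)-3-[(tert-butyldiphenylsilyloxy)methyl]-4-(3,4-dimethoxyphenyl)butanoic acid | CC(C)(C)[Si](c1ccccc1)(c1ccccc1)OC[C@H](Cc1ccc(OC)c(OC)c1)CC(=O)O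
A3 | alternative 2 | (4S,5S)-5-(3,4-dimethoxyphenyl)-4-[(E)-3-(3,4-dimethoxyphenyl)prop-2-en-1-yl]-2,2-dimethyl-1-oxa-2-silacyclopentane (cis) | C[Si]1(C)C[C@@H](C/C=C/c2ccc(OC)c(OC)c2)[C@H](O1)c3ccc(OC)c(OC)c3
A4 | alternative 2 | {[(S,E)-1,5-bis(3,4-dimethoxyphenyl)-2-methylidenepent-4-en-1-yl]oxy}dimethylsilane | C[SiH](C)O[C@@H](C(=C)C/C=C/c1ccc(OC)c(OC)c1)c1ccc(OC)c(OC)c1
A5 | alternative 3 | ethyl (2S,E)-2-[(S)-(3,4-dimethoxyphenyl)(hydroxy)methyl]-5-(3,4-dimethoxyphenyl)pent-4-enoate (syn) | CCOC(=O)[C@@H](C/C=C/c1ccc(OC)c(OC)c1)[C@H](O)c1ccc(OC)c(OC)c1
A6 | alternative 3 | racemic ethyl (E)-2-(3,4-dimethoxybenzoyl)-5-(3,4-dimethoxyphenyl)pent-4-enoate | CCOC(=O)C(C/C=C/c1ccc(OC)c(OC)c1)C(=O)c1ccc(OC)c(OC)c1
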